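**Small charge.** A small charge of free monomer stands in two flasks made up alike, amber to be read at 25 min and green at 100 min.

| setting | delta | zeta | amber | green |
|---|---|---|---|---|
| free monomer | 28 mM | 44 mM | 20 mM | 20 mM |
| transfer agent | 0.20 mM | 0.20 mM | 0.200 mM | 0.200 mM |
| initiator | 5 mol% | 5 mol% | 5 mol% | 5 mol% |
| remark | run made earlier | run made earlier |  |  |
| time |  |  | 25 min | 100 min |

| delta: time / min | delta: monomer in chains / % | zeta: time / min | zeta: monomer in chains / % |
|---|---|---|---|
| 4.00 | 19 | 2.00 | 16 |
| 8.00 | 36 | 3.00 | 22 |
| 12.0 | 46 | 6.00 | 46 |
| 15.0 | 52 | 10.0 | 57 |
| 20.0 | 64 | 15.0 | 75 |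
| 25.0 | 69 | 25.0 | 82 |

(standard deviation of a reading: 2 percentage points)

- the average divides the monomer in chains by the number of chains begun, living and dead together
- the numbers in the tables scatter with a standard deviation of 2 percentage points
- the earlier runs do not show the number of chains; that part of a forecast is a guess

* which of the two ends with the longer chains by the average number of monomer units in a chain (chains begun, living or dead) ("neither" if they lie within 10%) (amber / green / neither)
* average number of monomer units in a chain (chains begun, living or dead) at the end, amber
* average number of monomer units in a chain (chains begun, living or dead) at the end, green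

**The pace.** I watch the fraction of free monomer left, not the fraction made. The natural log of one over the fraction left, divided by the time, is the pace, a pseudo-first-order constant. As readings, delta with 36.0% left at 20.0 min has 0.0511 min⁻¹, and zeta with 25.0% left at 15.0 min has 0.0924 min⁻¹. That is 1.81 times the pace on 1.57 times the charge, so I use a straight line through both runs, not a proportion. At this charge it reads 0.0304 min⁻¹, the pace I carry.

**When you come.** Amber will have 46.8% of its free monomer left and green 4.78%, so I expect green to have the longer chains. The chain count is my guess: the geometric middle of 0.200 mM transfer agent and 1.00 mM initiator, 0.447 mM. That gives 23.8 units for amber and 42.6 for green. Leave both charges as they are, since the pace I carry is reckoned for this charge.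

**The result.** The forecast names green, with 52 units for amber and 82 for green, taking it that “the transfer agent sets the count”, at 0.22 mM of chains where I guessed 0.447 mM. The flasks give green, with 23.7 units for amber and 41.3 for green.

    free monomer + initiator → living end + monomer in chains (k = 1.60 M⁻¹ s⁻¹)
    free monomer + living end → monomer in chains + living end, rate k2*[living end]*[free monomer] (k = 1.90 M⁻¹ s⁻¹)
    living end + transfer agent → dead chain (kL = 17.0 M⁻¹ s⁻¹)
    free monomer + initiator → spent initiator (k = 2.00 M⁻¹ s⁻¹)

**Why green.** Green ends longer than amber because it stood longer: it has 41.3 units, against 23.7 with amber's time. At their times both flasks hold 0.244 mM living ends and 0.200 mM dead chains, while free monomer left is 45% in amber and 5.5% in green. Those fractions give a pace of 0.0323 min⁻¹ and 0.0290 min⁻¹, beside the 0.0304 min⁻¹ I carried. In a flask like green charged with 12 mM, the same line gives 0.00975 min⁻¹, hence 37.7% left at 100 min; that flask keeps 38% of its free monomer.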